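Target forms in the reaction phase and decomposes there, while the second phase holds it away from that decomposition.

    reagent in the reaction phase ⇌ reagent in the second phase, rate k1*([reagent in the reaction phase] - [reagent in the second phase]/K1) per volume of the first phase (K1 = 1.7, k1 = 2.7 s⁻¹)
    starting material + reagent in the reaction phase → target (k2 = 97 L mol⁻¹ s⁻¹)
    target ⇌ product in the second phase, rate k3*([target] - [product in the second phase]/K3) per volume of the first phase (K3 = 11, k3 = 0.058 s⁻¹)
    target → decomposed product (k4 = 0.010 s⁻¹)
    2 starting material → self-condensation product (k5 = 0.0024 L mol⁻¹ s⁻¹)
    target ⇌ isomer of the product (K6 = 0.55, k6 = 0.085 s⁻¹)
    starting material + protic impurity → quenched substrate (k7 = 4.8 L mol⁻¹ s⁻¹)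

starting material 0.020 M; reagent in the second phase 0.0240 M; protic impurity 4.00 mM; time 40 s; volume of the second phase over the first 2.0

- percent here means starting material units held: one self-condensation product counts as two
- what is said of target includes product in the second phase
- where a step has two of a species, its rate is k times that concentration squared, and two are used at each turn
- in the second phase: reagent in the second phase, product in the second phase; everything else is in the first
- charges count per volume of the first phase; a concentration in a rate is the amount of a species over the volume of its own phase; every rate counts per litre of the first phase
- run time (flask): 40 s

- target and product in the second phase together at 40 s, in percent of the starting material charged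
- the change that raises the amount of target and product in the second phase together at 40 s, in percent of the starting material charged most ("none" if none brings more than 2 percentage points) (teal / green / grey / none)
- amount of target and product in the second phase together at 40 s, in percent of the starting material charged, after teal

- teal: doubling the transfer coefficient of step 3, all else as stated
- green: doubling the transfer coefficient of step 1, all else as stated
- grey: doubling the amount of reagent in the second phase, all else as stated

Reagent crosses into the reaction phase at 2.7 s⁻¹, and there its half-life against starting material as charged is 0.36 s, so you can expect target to form early, well inside the 40 s. But formed is not kept: first-phase target goes over at 0.058 s⁻¹ or decomposes at 0.010 s⁻¹. The way back is weak, since partition ratio times volume ratio is 22.0, so the end state lies across the interface.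

Hence my rule: 85.3% is the capture share, the transfer coefficient over itself plus the decomposition constant, a selectivity between two first-order exits. Self-condensation changes nothing. The isomer relaxes with a half-life of 2.89 s, short against the run, and at equilibrium 64.5% of the first-phase pool is target. That slows both exits alike and leaves the capture share as it was.

Of each target that leaves the first-phase pool by these two exits, I therefore expect 85.3% to reach the second phase, and after teal 92.1%; what still stands in the pool at 40 s I do not reckon. Green and grey leave the capture share alone and can act on the amount formed, where my reckoning stops.

The forecast commits to 73%, teal and 81%, on the ground that “extraction beats isomer holdup and decomposition”.

The flask gives 72.9%, and teal gives 81.0%, a gain of 8.1 percentage points against 3.6 points for grey and 0.45 points for green. The flask's answer has moved by 5 points at reagent in the second phase 0.0189 M or starting material 0.0265 M. At 40.0 s the flask holds 59.6% product in the second phase and 10.9% decomposed product, a share of 84.5% beside the capture share of 85.3%. The neighbour charged with 0.080 M starting material holds 19.7% in the second phase, for which the capture share asks 3.39% decomposed product, and it holds 3.63%.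

(All constants belong to no real substance; the rest is arithmetic.)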